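**Plan**

- Retrosynthetic cuts: the quinone goes back to its hydroquinone (redox only), then O1–C2 of the pyran ring, then C3–C1' between the chroman and ring B, then C4–C4a between the three-carbon chain and ring A.
- Enabling feature: ring B is a 2,3-dimethoxy-1,4-benzoquinone whose other C=C edge carries one carbon substituent only, chroman C3. C3 lies between C2 (alcohol-level carbon on O1) and C4 (benzylic to ring A), so it is the α-carbon of a ring A 3-arylpropanal and C1' is one of two equivalent CH positions of the symmetric quinone.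
- Forward order: ring A is bought as an arene and given its chain by a Heck reaction. The aldehyde α-carbon is then joined to the quinone, which aromatises and closes a temporary five-membered furanol ring. Reduction opens that ring, the pyran ring is closed through O1–C2, and the quinone is regenerated last.
- Stereochemistry: C3 is the only stereocentre. It is set in the enamine arylation by the (R)-diphenylprolinol silyl ether catalyst, and no later step breaks a bond at C3.

Key step: step 7

Remark: chroman numbering (O1, C2, C3, C4, C4a, C5–C8, C8a; primed numbers for ring B) is used and the target is (3S), from C2 > C1' > C4 > H. The sense of induction in step 7 is assigned from the steric-shielding model of diarylprolinol silyl ether enamines.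

**Route**

Step 1
Reactants: 1 2-hydroxy-3,4-dimethoxybenzaldehyde
Product: 2 2-(benzyloxy)-3,4-dimethoxybenzaldehyde
Conditions: BnBr, K2CO3, DMF, 60 °C
Reagents that add atoms: benzyl bromide, BrCc1ccccc1
Why: Williamson etherification of the phenoxide installs the benzyl ether that will release the C8 phenol by hydrogenolysis at the end.

Step 2
Reactants: 2 2-(benzyloxy)-3,4-dimethoxybenzaldehyde
Product: 4 2-(benzyloxy)-3,4-dimethoxyphenol, via aryl formate 3 (not isolated)
Conditions: mCPBA, CH2Cl2, 0 °C to rt; aqueous NaHCO3 wash; then K2CO3 (cat.), MeOH, rt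
Reagents that add atoms: 3-chloroperoxybenzoic acid, OOC(=O)c1cccc(Cl)c1
Why: Baeyer–Villiger (Dakin-type) oxidation, in which the electron-rich aryl group migrates to give the aryl formate, whose methanolysis frees the phenol oxygen that becomes O1.

Step 3
Reactants: 4 2-(benzyloxy)-3,4-dimethoxyphenol
Product: 5 2-(benzyloxy)-6-iodo-3,4-dimethoxyphenol
Conditions: I2, NaHCO3, THF/H2O, 0 °C to rt
Reagents that add atoms: iodine, [I][I]
Why: Electrophilic aromatic iodination of the phenoxide, which directs to its only free ortho carbon (para carries methoxy), a site also para to a methoxy group, so the position para to the benzyloxy group should not compete.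

Step 4
Reactants: 5 2-(benzyloxy)-6-iodo-3,4-dimethoxyphenol
Product: 6 3-(benzyloxy)-1-iodo-4,5-dimethoxy-2-(methoxymethoxy)benzene
Conditions: NaH, MOMCl, THF, 0 °C to rt
Reagents that add atoms: chloromethyl methyl ether, COCCl
Why: O-alkylation of the sodium phenoxide gives an acetal ether that tolerates the palladium, enamine, borohydride and carbonate steps and is later removed by acid without loss of benzyl ethers.

Step 5
Reactants: 6 3-(benzyloxy)-1-iodo-4,5-dimethoxy-2-(methoxymethoxy)benzene; 7 allyl alcohol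
Product: 8 3-[3-(benzyloxy)-4,5-dimethoxy-2-(methoxymethoxy)phenyl]propanal
Conditions: Pd(OAc)2 (5 mol%), Bu4NCl, NaHCO3, DMF, 45 °C
Reagents that add atoms: none
Why: Mizoroki–Heck arylation of allyl alcohol under ligand-free phase-transfer (Jeffery) conditions, where the aryl group adds to the terminal alkene carbon and β-hydride elimination toward the carbinol gives an enol that tautomerises to the saturated aldehyde.

Step 6
Reactants: 9 2,3-dimethoxyphenol
Product: 10 2,3-dimethoxy-1,4-benzoquinone
Conditions: potassium nitrosodisulfonate (KSO3)2NO (2.2 equiv), KH2PO4, H2O/acetone, 0 °C to rt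
Reagents that add atoms: potassium nitrosodisulfonate, [K+].[K+].[O-]S(=O)(=O)N([O])S(=O)(=O)[O-]
Why: Teuber oxidation, in which two equivalents of the nitroxyl radical convert a phenol with a free para position into the para-quinone while the methoxy groups stay.

Step 7
Reactants: 8 3-[3-(benzyloxy)-4,5-dimethoxy-2-(methoxymethoxy)phenyl]propanal; 10 2,3-dimethoxy-1,4-benzoquinone
Product: 12 (3S)-3-[3-(benzyloxy)-4,5-dimethoxy-2-(methoxymethoxy)benzyl]-6,7-dimethoxy-2,3-dihydro-1-benzofuran-2,5-diol as a mixture of C2 anomers, via hydroxy aldehyde 11 (not isolated)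
Conditions: (R)-2-[diphenyl(trimethylsilyloxy)methyl]pyrrolidine (20 mol%), EtOH/H2O, −20 to 0 °C, Ar; 8 in slight excess over 10
Reagents that add atoms: none
Why: The amine condenses with the unbranched aldehyde 8 to a single E-enamine whose α-carbon adds in conjugate fashion to the unsubstituted C5=C6 edge of quinone 10; enolisation aromatises ring B to the hydroquinone and hydrolysis of the iminium returns the catalyst and hydroxy aldehyde 11. The closest known reaction type is the amine-catalysed enantioselective α-arylation of aldehydes with 1,4-quinones, applied here to a dialkoxy quinone. The one ring closed is the five-membered furanol ring, by 5-exo-trig addition of the hydroquinone OH ortho to the new C–C bond onto the aldehyde carbonyl. The C3 stereocentre is controlled by the diphenyl(trimethylsilyloxy)methyl group of the (R)-catalyst, which blocks one face of the s-trans E-enamine so that the quinone approaches the other and (S) is expected; the lactol carbon forms as both anomers, which does not matter because it is reduced in step 8. The step needs enantioface selectivity (catalyst), mono-addition (the lactol caps one hydroquinone oxygen and so resists re-oxidation by 10, helped by the slight excess of aldehyde) and protection of the new centre from enolisation (lactol formation removes the free aldehyde). Site selectivity on the quinone needs no control, since C5 and C6 are equivalent and the methoxy-bearing edge is a deactivated vinylogous ester.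

Step 8
Reactants: 12 (3S)-3-[3-(benzyloxy)-4,5-dimethoxy-2-(methoxymethoxy)benzyl]-6,7-dimethoxy-2,3-dihydro-1-benzofuran-2,5-diol
Product: 13 2-[(2S)-1-[3-(benzyloxy)-4,5-dimethoxy-2-(methoxymethoxy)phenyl]-3-hydroxypropan-2-yl]-5,6-dimethoxybenzene-1,4-diol
Conditions: NaBH4, EtOH, 0 °C, Ar
Reagents that add atoms: none
Why: Borohydride reduction of a lactol, in which the hemiacetal ring of 12 stands in ring–chain equilibrium with its open hydroxy aldehyde tautomer and that carbonyl is reduced faster than it enolises, so C3 keeps its configuration and the hydroquinone stays in the reduced state.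

Step 9
Reactants: 13 2-[(2S)-1-[3-(benzyloxy)-4,5-dimethoxy-2-(methoxymethoxy)phenyl]-3-hydroxypropan-2-yl]-5,6-dimethoxybenzene-1,4-diol
Product: 14 (2S)-2-[2,5-bis(benzyloxy)-3,4-dimethoxyphenyl]-3-[3-(benzyloxy)-4,5-dimethoxy-2-(methoxymethoxy)phenyl]propan-1-ol
Conditions: BnBr (2.4 equiv), K2CO3, Na2S2O4 (cat.), DMF, rt to 50 °C, Ar
Reagents that add atoms: benzyl bromide, BrCc1ccccc1
Why: Williamson etherification in which carbonate ionises only the two hydroquinone hydroxyls and not the primary alcohol, with argon and a trace of dithionite guarding against air oxidation; the benzyl ethers keep the 2'-oxygen out of the later ring closure.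

Step 10
Reactants: 14 (2S)-2-[2,5-bis(benzyloxy)-3,4-dimethoxyphenyl]-3-[3-(benzyloxy)-4,5-dimethoxy-2-(methoxymethoxy)phenyl]propan-1-ol
Product: 15 2-(benzyloxy)-6-{(2S)-2-[2,5-bis(benzyloxy)-3,4-dimethoxyphenyl]-3-hydroxypropyl}-3,4-dimethoxyphenol
Conditions: HCl (cat.), MeOH/THF, 45 °C
Reagents that add atoms: none
Why: Acid-catalysed acetal solvolysis removes the methoxymethyl group, while benzyl ethers, methyl ethers and the primary alcohol are inert.

Step 11
Reactants: 15 2-(benzyloxy)-6-{(2S)-2-[2,5-bis(benzyloxy)-3,4-dimethoxyphenyl]-3-hydroxypropyl}-3,4-dimethoxyphenol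
Product: 16 (3S)-8-(benzyloxy)-3-[2,5-bis(benzyloxy)-3,4-dimethoxyphenyl]-6,7-dimethoxy-3,4-dihydro-2H-chromene
Conditions: PPh3, DIAD, THF, 0 °C to rt
Reagents that add atoms: none
Why: Intramolecular Mitsunobu etherification, in which the primary alcohol is activated as an alkoxyphosphonium ion and displaced by the ring A phenoxide in a 6-exo-tet closure that forms O1–C2 without breaking a bond at C3.

Step 12
Reactants: 16 (3S)-8-(benzyloxy)-3-[2,5-bis(benzyloxy)-3,4-dimethoxyphenyl]-6,7-dimethoxy-3,4-dihydro-2H-chromene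
Product: 18 5-[(3S)-8-hydroxy-6,7-dimethoxy-3,4-dihydro-2H-chromen-3-yl]-2,3-dimethoxycyclohexa-2,5-diene-1,4-dione, via hydroquinone triol 17 (not isolated)
Conditions: H2 (1 atm), 10% Pd/C, EtOAc/MeOH, rt; filter under Ar; then Ag2O (1.2 equiv), Na2SO4, Et2O, rt
Reagents that add atoms: none
Why: Catalytic hydrogenolysis cleaves the three benzyl aryl ethers, and Ag2O then dehydrogenates only the para-hydroquinone of ring B, whose oxidation potential lies far below that of the single ring A phenol, under neutral conditions that leave C3 untouched.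

**Compound list**

1 | 2-hydroxy-3,4-dimethoxybenzaldehyde | COc1ccc(C=O)c(O)c1OC | starting material
2 | 2-(benzyloxy)-3,4-dimethoxybenzaldehyde | COc1ccc(C=O)c(OCc2ccccc2)c1OC | intermediate
3 | 2-(benzyloxy)-3,4-dimethoxyphenyl formate | COc1ccc(OC=O)c(OCc2ccccc2)c1OC | intermediate
4 | 2-(benzyloxy)-3,4-dimethoxyphenol | COc1ccc(O)c(OCc2ccccc2)c1OC | intermediate
5 | 2-(benzyloxy)-6-iodo-3,4-dimethoxyphenol | COc1cc(I)c(O)c(OCc2ccccc2)c1OC | intermediate
6 | 3-(benzyloxy)-1-iodo-4,5-dimethoxy-2-(methoxymethoxy)benzene | COCOc1c(I)cc(OC)c(OC)c1OCc1ccccc1 | intermediate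
7 | allyl alcohol | C=CCO | starting material
8 | 3-[3-(benzyloxy)-4,5-dimethoxy-2-(methoxymethoxy)phenyl]propanal | O=CCCc1cc(OC)c(OC)c(OCc2ccccc2)c1OCOC | intermediate
9 | 2,3-dimethoxyphenol | COc1cccc(O)c1OC | starting material
10 | 2,3-dimethoxy-1,4-benzoquinone | COC1=C(OC)C(=O)C=CC1=O | intermediate
11 | (2S)-3-[3-(benzyloxy)-4,5-dimethoxy-2-(methoxymethoxy)phenyl]-2-(2,5-dihydroxy-3,4-dimethoxyphenyl)propanal | O=C[C@H](c1cc(O)c(OC)c(OC)c1O)Cc1cc(OC)c(OC)c(OCc2ccccc2)c1OCOC | intermediate
12 | (3S)-3-[3-(benzyloxy)-4,5-dimethoxy-2-(methoxymethoxy)benzyl]-6,7-dimethoxy-2,3-dihydro-1-benzofuran-2,5-diol (C2 anomers) | OC1Oc2c(OC)c(OC)c(O)cc2[C@@H]1Cc1cc(OC)c(OC)c(OCc2ccccc2)c1OCOC | intermediate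
13 | 2-[(2S)-1-[3-(benzyloxy)-4,5-dimethoxy-2-(methoxymethoxy)phenyl]-3-hydroxypropan-2-yl]-5,6-dimethoxybenzene-1,4-diol | OC[C@H](c1cc(O)c(OC)c(OC)c1O)Cc1cc(OC)c(OC)c(OCc2ccccc2)c1OCOC | intermediate
14 | (2S)-2-[2,5-bis(benzyloxy)-3,4-dimethoxyphenyl]-3-[3-(benzyloxy)-4,5-dimethoxy-2-(methoxymethoxy)phenyl]propan-1-ol | OC[C@H](c1cc(OCc2ccccc2)c(OC)c(OC)c1OCc1ccccc1)Cc1cc(OC)c(OC)c(OCc2ccccc2)c1OCOC | intermediate
15 | 2-(benzyloxy)-6-{(2S)-2-[2,5-bis(benzyloxy)-3,4-dimethoxyphenyl]-3-hydroxypropyl}-3,4-dimethoxyphenol | OC[C@H](c1cc(OCc2ccccc2)c(OC)c(OC)c1OCc1ccccc1)Cc1cc(OC)c(OC)c(OCc2ccccc2)c1O | intermediate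
16 | (3S)-8-(benzyloxy)-3-[2,5-bis(benzyloxy)-3,4-dimethoxyphenyl]-6,7-dimethoxy-3,4-dihydro-2H-chromene | COc1cc2c(c(OCc3ccccc3)c1OC)OC[C@H](c1cc(OCc3ccccc3)c(OC)c(OC)c1OCc1ccccc1)C2 | intermediate
17 | 2-[(3S)-8-hydroxy-6,7-dimethoxy-3,4-dihydro-2H-chromen-3-yl]-5,6-dimethoxybenzene-1,4-diol | COc1cc2c(c(O)c1OC)OC[C@H](c1cc(O)c(OC)c(OC)c1O)C2 | intermediate
18 | 5-[(3S)-8-hydroxy-6,7-dimethoxy-3,4-dihydro-2H-chromen-3-yl]-2,3-dimethoxycyclohexa-2,5-diene-1,4-dione | COC1=C(OC)C(=O)C([C@H]2COc3c(cc(OC)c(OC)c3O)C2)=CC1=O | target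

Total step count: 12. Longest linear sequence: 11 steps (steps 1–5 and 7–12, from 1); the quinone branch (step 6) joins at step 7.

**Steps most likely to fail**

Step 7. The enamine may add too slowly to the doubly methoxy-deactivated quinone. Redox exchange between the hydroquinone product and unreacted quinone, conjugate addition of the amine catalyst to the quinone and self-condensation of the aldehyde could then take over, or the facial selectivity could fall short. The fallback is an auxiliary-controlled benzylation (Evans alkylation), which forms C3–C4 instead of C3–C1' and needs no quinone electrophile. It sets out from quinone 10 and aryl iodide 6 and returns to the route at alcohol 14.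

For the ring B piece, quinone 10 would be reduced with Na2S2O4 to 2,3-dimethoxybenzene-1,4-diol F1 and benzylated (BnBr, K2CO3, DMF) to 1,4-bis(benzyloxy)-2,3-dimethoxybenzene F2. NBS in MeCN brominates one of its two equivalent free positions to give 1,4-bis(benzyloxy)-5-bromo-2,3-dimethoxybenzene F3. Palladium-catalysed α-arylation of tert-butyl acetate (Pd(dba)2, P(t-Bu)3, LiN(SiMe3)2, toluene) gives tert-butyl [2,5-bis(benzyloxy)-3,4-dimethoxyphenyl]acetate F4, which CF3CO2H in CH2Cl2 at 0 °C cleaves to [2,5-bis(benzyloxy)-3,4-dimethoxyphenyl]acetic acid F5. Pivaloyl chloride and Et3N in THF at −20 °C convert the acid into [2,5-bis(benzyloxy)-3,4-dimethoxyphenyl]acetic 2,2-dimethylpropanoic anhydride F6. Without isolation, LiCl and (S)-4-benzyl-1,3-oxazolidin-2-one are added, and acylation at the less hindered carbonyl gives (4S)-4-benzyl-3-{[2,5-bis(benzyloxy)-3,4-dimethoxyphenyl]acetyl}-1,3-oxazolidin-2-one F7.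

For the ring A piece, iodide 6 undergoes iodine–magnesium exchange with i-PrMgCl·LiCl to give [3-(benzyloxy)-4,5-dimethoxy-2-(methoxymethoxy)phenyl]magnesium chloride F8. Paraformaldehyde traps it as [3-(benzyloxy)-4,5-dimethoxy-2-(methoxymethoxy)phenyl]methanol F9, and CBr4/PPh3 converts that to 3-(benzyloxy)-1-(bromomethyl)-4,5-dimethoxy-2-(methoxymethoxy)benzene F10.

For the union, the sodium Z-enolate of the acyl oxazolidinone (NaN(SiMe3)2, THF, −78 °C) is alkylated by the benzylic bromide on the face away from the auxiliary benzyl group. This should give (4S)-4-benzyl-3-{(2S)-2-[2,5-bis(benzyloxy)-3,4-dimethoxyphenyl]-3-[3-(benzyloxy)-4,5-dimethoxy-2-(methoxymethoxy)phenyl]propanoyl}-1,3-oxazolidin-2-one F11. LiBH4 in wet THF then removes the auxiliary reductively and delivers 14.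

Step 5. With allyl alcohol the aryl–palladium intermediate can insert at the internal alkene carbon or eliminate hydride away from the carbinol, which would divert material to the branched aldehyde and to allylic alcohols. The fallback builds the chain at the ester oxidation level, where insertion and elimination have only one course. It sets out from iodide 6 and returns at aldehyde 8. Heck coupling of 6 with methyl acrylate (Pd(OAc)2, Bu4NBr, K2CO3, DMF, 80 °C) gives methyl (2E)-3-[3-(benzyloxy)-4,5-dimethoxy-2-(methoxymethoxy)phenyl]prop-2-enoate F12. Conjugate reduction with magnesium in methanol, which spares benzyl ethers, gives methyl 3-[3-(benzyloxy)-4,5-dimethoxy-2-(methoxymethoxy)phenyl]propanoate F13. Partial reduction with i-Bu2AlH in toluene at −78 °C gives 8.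

Step 11. The phenol is doubly ortho-substituted and electron-rich, hence a weak acid and a hindered nucleophile. The alkoxyphosphonium intermediate may therefore lose the benzylic C3 hydrogen by elimination or be intercepted by the hydrazide instead of cyclising. The fallback replaces the redox condensation by a stepwise sulfonate displacement. It sets out from alcohol 14 and returns at chroman 16. Mesylation of 14 (MsCl, Et3N, CH2Cl2, 0 °C) gives (2S)-2-[2,5-bis(benzyloxy)-3,4-dimethoxyphenyl]-3-[3-(benzyloxy)-4,5-dimethoxy-2-(methoxymethoxy)phenyl]propyl methanesulfonate F14. HCl in MeOH/THF at rt removes the methoxymethyl group to give (2S)-3-[3-(benzyloxy)-2-hydroxy-4,5-dimethoxyphenyl]-2-[2,5-bis(benzyloxy)-3,4-dimethoxyphenyl]propyl methanesulfonate F15. K2CO3 in DMF closes the pyran ring by intramolecular Williamson etherification (6-exo-tet) to give 16.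

**Further compounds**

F1 | step 7 | 2,3-dimethoxybenzene-1,4-diol | COc1c(O)ccc(O)c1OC
F2 | step 7 | 1,4-bis(benzyloxy)-2,3-dimethoxybenzene | COc1c(OCc2ccccc2)ccc(OCc2ccccc2)c1OC
F3 | step 7 | 1,4-bis(benzyloxy)-5-bromo-2,3-dimethoxybenzene | COc1c(OCc2ccccc2)cc(Br)c(OCc2ccccc2)c1OC
F4 | step 7 | tert-butyl [2,5-bis(benzyloxy)-3,4-dimethoxyphenyl]acetate | CC(C)(C)OC(=O)Cc1cc(OCc2ccccc2)c(OC)c(OC)c1OCc1ccccc1
F5 | step 7 | [2,5-bis(benzyloxy)-3,4-dimethoxyphenyl]acetic acid | OC(=O)Cc1cc(OCc2ccccc2)c(OC)c(OC)c1OCc1ccccc1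
F6 | step 7 | [2,5-bis(benzyloxy)-3,4-dimethoxyphenyl]acetic 2,2-dimethylpropanoic anhydride | CC(C)(C)C(=O)OC(=O)Cc1cc(OCc2ccccc2)c(OC)c(OC)c1OCc1ccccc1
F7 | step 7 | (4S)-4-benzyl-3-{[2,5-bis(benzyloxy)-3,4-dimethoxyphenyl]acetyl}-1,3-oxazolidin-2-one | O=C(Cc1cc(OCc2ccccc2)c(OC)c(OC)c1OCc1ccccc1)N1C(=O)OC[C@@H]1Cc1ccccc1
F8 | step 7 | [3-(benzyloxy)-4,5-dimethoxy-2-(methoxymethoxy)phenyl]magnesium chloride | COCOc1c([Mg]Cl)cc(OC)c(OC)c1OCc1ccccc1
F9 | step 7 | [3-(benzyloxy)-4,5-dimethoxy-2-(methoxymethoxy)phenyl]methanol | OCc1cc(OC)c(OC)c(OCc2ccccc2)c1OCOC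
F10 | step 7 | 3-(benzyloxy)-1-(bromomethyl)-4,5-dimethoxy-2-(methoxymethoxy)benzene | BrCc1cc(OC)c(OC)c(OCc2ccccc2)c1OCOC
F11 | step 7 | (4S)-4-benzyl-3-{(2S)-2-[2,5-bis(benzyloxy)-3,4-dimethoxyphenyl]-3-[3-(benzyloxy)-4,5-dimethoxy-2-(methoxymethoxy)phenyl]propanoyl}-1,3-oxazolidin-2-one | O=C([C@H](c1cc(OCc2ccccc2)c(OC)c(OC)c1OCc1ccccc1)Cc1cc(OC)c(OC)c(OCc2ccccc2)c1OCOC)N1C(=O)OC[C@@H]1Cc1ccccc1
F12 | step 5 | methyl (2E)-3-[3-(benzyloxy)-4,5-dimethoxy-2-(methoxymethoxy)phenyl]prop-2-enoate | COC(=O)/C=C/c1cc(OC)c(OC)c(OCc2ccccc2)c1OCOC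
F13 | step 5 | methyl 3-[3-(benzyloxy)-4,5-dimethoxy-2-(methoxymethoxy)phenyl]propanoate | COC(=O)CCc1cc(OC)c(OC)c(OCc2ccccc2)c1OCOC
F14 | step 11 | (2S)-2-[2,5-bis(benzyloxy)-3,4-dimethoxyphenyl]-3-[3-(benzyloxy)-4,5-dimethoxy-2-(methoxymethoxy)phenyl]propyl methanesulfonate | CS(=O)(=O)OC[C@H](c1cc(OCc2ccccc2)c(OC)c(OC)c1OCc1ccccc1)Cc1cc(OC)c(OC)c(OCc2ccccc2)c1OCOC
F15 | step 11 | (2S)-3-[3-(benzyloxy)-2-hydroxy-4,5-dimethoxyphenyl]-2-[2,5-bis(benzyloxy)-3,4-dimethoxyphenyl]propyl methanesulfonate | CS(=O)(=O)OC[C@H](c1cc(OCc2ccccc2)c(OC)c(OC)c1OCc1ccccc1)Cc1cc(OC)c(OC)c(OCc2ccccc2)c1O
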